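(The numbers belong to no real substance, and the outcome is calculated.)

In a one-step world, a unit of free monomer facing a fixed population of ends decays by a plain exponential; we ask how far that carries when ends die and monomer arrives late.

free monomer 14 mM (fed, over 1.0 min); initiator 70 µM; time 12 min; the fed solution adds 0.10 times the starting volume

    free monomer + initiator → living end + monomer in chains (k1 = 75 /M/s)
    free monomer + living end → monomer in chains + living end, rate k2*[living end]*[free monomer] (k2 = 1100 /M/s)
    living end → dead end (k3 = 0.055 /s)

- every charge counts on the volume at the start, and the solution that is fed holds the whole dose
- the average divides the monomer in chains by the number of chains begun, living and dead together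
- run time (flask): 12 min

1. average number of monomer units in a chain (chains begun, living or dead) at 12 min
2. part of the free monomer that has reacted at 12 min

Free monomer is lost pseudo-first-order at the propagation constant times [living end], and an end lasts 18.2 s on average. So the initiator charge offers the exposure, the propagation constant times that charge over the death constant, which is 1.40 e-folds for a unit present throughout.

From above, with the charge present from the start, conversion reaches 75.3%. But ends live shorter than the feed lasts, so we tighten. Under rising [free monomer] the initiator's half-life is about 8.90 s, shorter than the feed, so we take this fast step as finished there and count each initiator as one chain. Monomer fed by then meets the full exposure and later monomer meets less, which gives a mean share of 0.433. Survival is convex in exposure, so our bracket tops at the exponential of the mean, 45.5%. Its floor, the share times the full-exposure conversion with the fed volume's dilution counted, is 31.2%. Multiplying by charge over chains, our reckoned length lies between 62.4 and 90.9.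

The forecast, 81 and 40.5%, on the ground that “monomer fed late mostly survives”, stands inside this bracket.

The flask gives 80.1 and 40.1%, also inside. At 1.00 min it held 65.3% free monomer and 0.00431 mM living end, an exposure left of 0.0863, which reckons down to 59.9%; the flask holds 59.9% at 12 min. A neighbour flask, the same but with 0.042 mM initiator, has exposure 0.840 and bracket 23.1% to 30.5%; its conversion is 27.7%. Run on to 120 min, the flask still gives 80.1 and 40.1%.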